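**Retrosynthetic overview**
1. Target ⇒ cis-5,6-epoxide opened at C5 by isovalerate (gives the C5 ester and the free C6–OH); the C9 isobutyrate comes from simple acylation.
2. α-Methylene lactone ⇒ C7 isopropenyl group plus C8–OH (allylic oxidation, oxidative lactonisation).
3. Ten-membered ring ⇒ anionic oxy-Cope ([3,3]) of a cis-1-vinyl-2-(E)-propenylcyclohexanol: forms C3–C4, sets C4, gives the C1 ketone and a Z C5=C6 alkene.
4. Cyclohexanone ⇒ (R)-carvone: C7 is bought; C8 by Rubottom oxidation, C9 by Luche reduction, C10 by OH-directed dihydroxylation, C6 by enolate allylation.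
5. Ring order: cyclohexane (from carvone) → cyclodecenone (oxy-Cope) → γ-lactone; the oxirane is transient.

Convention used throughout: target numbering C1 (ketone), C2, C3, C4 (CHMe), C5, C6, C7 (bears C11(=C13H2)–C12), C8 (lactone O), C9, C10 (C–Me). In the cyclohexane intermediates the ring is C1–C6–C7–C8–C9–C10, and β means the face carrying the C7 isopropenyl group. Carvone C1/C2/C3/C4/C5/C6 become C9/C10/C1/C6/C7/C8.

**Route**

Step 1
Reactants: 1 (R)-(−)-carvone
Product: 3 trans-8-silyloxy enone, via silyl dienol ether 2 (not isolated)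
Conditions: LDA, THF, −78 °C; Et3SiCl; then mCPBA, CH2Cl2, −20 °C
Reagents that add atoms: chlorotriethylsilane CC[Si](Cl)(CC)CC; mCPBA OOC(=O)c1cccc(Cl)c1
Why: Kinetic α′-deprotonation gives the cross-conjugated silyl dienol ether, and Rubottom oxidation (epoxidation of the enol ether anti to the neighbouring isopropenyl group, then silyl shift) places the C8 oxygen trans to the C7 side chain.

Step 2
Reactants: 3 trans-8-silyloxy enone
Product: 4 allylic alcohol
Conditions: NaBH4, CeCl3·7H2O, MeOH, −78 °C
Reagents that add atoms: none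
Why: Luche 1,2-reduction with axial hydride delivery to the half-chair enone gives the all-equatorial alcohol (C9–OH β, trans to C8–O and cis to isopropenyl), as in carvone → cis-carveol.

Step 3
Reactants: 4 allylic alcohol
Product: 6 triol, via osmate ester chelate 5 (not isolated)
Conditions: OsO4 (1.05 equiv), TMEDA, CH2Cl2, −78 °C; then aq. Na2SO3, THF, 40 °C
Reagents that add atoms: osmium tetroxide O=[Os](=O)(=O)=O
Why: Donohoe hydrogen-bond-directed dihydroxylation delivers OsO4·TMEDA from the free C9–OH to the β face of the ring alkene only (the remote isopropenyl is not directed), setting C10–OH and C1–OH cis to C9–OH.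

Step 4
Reactants: 6 triol
Product: 7 C1 ketone diol
Conditions: IBX (1.2 equiv), DMSO, 25 °C
Reagents that add atoms: none
Why: IBX oxidises secondary alcohols without cleaving 1,2-diols, and the C1–OH (next to a CH2) is far more accessible than the C9–OH (wedged between quaternary C10 and the silyloxy-bearing C8), so the ketone forms at C1 while the tertiary C10–OH is inert.

Step 5
Reactants: 7 C1 ketone diol
Product: 8 acetonide ketone
Conditions: 2-methoxypropene, PPTS (cat.), CH2Cl2, 0 °C
Reagents that add atoms: 2-methoxypropene COC(C)=C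
Why: Acid-catalysed transketalisation can only bridge the one remaining cis 1,2-diol (C9/C10), and PPTS is too weak to touch the isopropenyl group or the silyl ether.

Step 6
Reactants: 8 acetonide ketone
Product: 10 allyl ketone, via lithium enolate 9 (not isolated)
Conditions: LDA, THF, −78 °C; allyl bromide, DMPU, −78 → −40 °C
Reagents that add atoms: allyl bromide C=CCBr
Why: Only C6 carries enolisable hydrogens, and SN2 allylation of the enolate occurs on the face opposite the adjacent C7 isopropenyl group, giving the trans (equatorial, α) C6 allyl group.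

Step 7
Reactants: 10 allyl ketone
Product: 11 vinyl carbinol
Conditions: vinylmagnesium bromide, CeCl3, THF, −78 → 0 °C
Reagents that add atoms: vinylmagnesium bromide C=C[Mg]Br
Why: Organocerium 1,2-addition to the hindered ketone proceeds by axial attack anti to the axial C10–O bond (Felkin–Anh polar model, and away from the acetonide), so the vinyl group ends up axial and cis to the equatorial allyl group.

Step 8
Reactants: 11 vinyl carbinol
Product: 12 (E)-propenyl carbinol
Conditions: [Cp*Ru(MeCN)(L)]PF6 (2 mol %; L = 2-(iPr2P)-4-tBu-1-methylimidazole), acetone, 40 °C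
Reagents that add atoms: none
Why: Selective one-position alkene isomerisation converts the allyl terminus into the (E)-prop-1-enyl group; the vinyl group (no allylic hydrogen) and the 1,1-disubstituted isopropenyl group are not substrates.

Step 9
Reactants: 12 (E)-propenyl carbinol
Product: 14 Z-cyclodecenone, via potassium enolate 13 (not isolated)
Conditions: KHMDS, 18-crown-6, THF, 0 → 25 °C; AcOH, −78 °C
Reagents that add atoms: none
Why: Anionic oxy-Cope [3,3]-sigmatropic rearrangement through a chair transition state breaks C1–C6 and forms C3–C4; the axial vinyl group forces the C6–C7 bond pseudo-axial (Z C5=C6), the (E)-propenyl methyl sits pseudo-equatorial (4R), and the enolate is protonated to the C1 ketone.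

Step 10
Reactants: 14 Z-cyclodecenone
Product: 15 C12 allylic alcohol
Conditions: SeO2 (0.5 equiv), t-BuOOH, CH2Cl2, 25 °C
Reagents that add atoms: selenium dioxide O=[Se]=O (oxygen carrier); tert-butyl hydroperoxide CC(C)(C)OO
Why: SeO2 allylic oxidation (ene reaction, then [2,3]-shift) prefers the more nucleophilic 1,1-disubstituted alkene and its methyl group over the ring methine, giving the 2-substituted prop-2-en-1-ol.

Step 11
Reactants: 15 C12 allylic alcohol
Product: 16 tetraol ketone
Conditions: AcOH/H2O (4:1), 45 °C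
Reagents that add atoms: none
Why: Mild aqueous acid hydrolyses the triethylsilyl ether and the isopropylidene acetal in one operation; it is too weak to protonate the Z-alkene or promote transannular reactions of the ketone.

Step 12
Reactants: 16 tetraol ketone
Product: 19 hydroxy lactone, via enal 17 (not isolated), via lactol 18 (not isolated)
Conditions: MnO2 (activated, excess), CH2Cl2, 25 °C
Reagents that add atoms: none
Why: MnO2 oxidises only the allylic primary alcohol; the enal is trapped by C8–OH as the five-membered lactol (favoured over the six-membered one through C9–OH), which as an allylic hemiacetal is oxidised on to the α-methylene-γ-lactone with no stereocentre touched.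

Step 13
Reactants: 19 hydroxy lactone
Product: 20 C9 isobutyrate
Conditions: isobutyric anhydride, DMAP (cat.), Et3N, CH2Cl2, 0 °C
Reagents that add atoms: isobutyric anhydride CC(C)C(=O)OC(=O)C(C)C
Why: DMAP-catalysed acylation takes the only secondary alcohol; the tertiary C10–OH does not react under these conditions.

Step 14
Reactants: 20 C9 isobutyrate
Product: 21 cis-5,6-epoxide
Conditions: dimethyldioxirane, acetone, −20 → 0 °C
Reagents that add atoms: dimethyldioxirane CC1(C)OO1
Why: Neutral DMDO epoxidises the electron-rich Z-alkene (not the electron-poor methylene lactone) from the outer face of the ring, opposite ring carbons C3 and C8 when both allylic hydrogens lie in the alkene plane (allylic 1,3-strain), giving the (5S,6R)-oxirane.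

Step 15
Reactants: 21 cis-5,6-epoxide
Product: 22 target CNP0203887.1
Conditions: isovaleric acid (3 equiv), Co(salen) (10 mol %), iPr2NEt, air, t-BuOMe, 25–40 °C
Reagents that add atoms: isovaleric acid CC(C)CC(O)=O
Why: Cobalt–salen carboxylate epoxide opening (SN2, achiral catalyst) should put isovalerate on C5 with inversion rather than on C6 (next to ring-fusion carbon C7 and inductively deactivated by the lactone), giving the 5R ester and leaving the oxirane oxygen as the 6R alcohol.

**Compound list**

1 | (R)-(−)-carvone, (5R)-2-methyl-5-(prop-1-en-2-yl)cyclohex-2-en-1-one | CC1=CC[C@H](CC1=O)C(C)=C | starting material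
2 | (R)-triethyl{[6-methyl-3-(prop-1-en-2-yl)cyclohexa-1,5-dien-1-yl]oxy}silane (cross-conjugated silyl dienol ether of 1) | CC[Si](CC)(CC)OC1=C[C@H](C(C)=C)CC=C1C | intermediate
3 | (5S,6S)-2-methyl-5-(prop-1-en-2-yl)-6-(triethylsilyloxy)cyclohex-2-en-1-one (C8–OSiEt3 α, trans to isopropenyl) | CC[Si](CC)(CC)O[C@H]1[C@H](C(C)=C)CC=C(C)C1=O | intermediate
4 | allylic alcohol from 3: C9–OH β (cis to isopropenyl, trans to C8–OSiEt3), C10=C1 alkene | CC[Si](CC)(CC)O[C@H]1[C@H](C(C)=C)CC=C(C)[C@@H]1O | intermediate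
5 | hexavalent osmium glycolate–TMEDA chelate on the β face of C10/C1 of 4 | CC[Si](CC)(CC)O[C@H]1[C@H](C(C)=C)C[C@@H]2O[Os-2]3(=O)(=O)([N+](C)(C)CC[N+]3(C)C)O[C@]2(C)[C@@H]1O | intermediate
6 | triol: C9–OH, C10–OH and C1–OH all β; C8–OSiEt3 α; C7 isopropenyl β | CC[Si](CC)(CC)O[C@H]1[C@H](C(C)=C)C[C@H](O)[C@](C)(O)[C@@H]1O | intermediate
7 | C1 ketone with tertiary C10–OH β, C9–OH β, C8–OSiEt3 α | CC[Si](CC)(CC)O[C@H]1[C@H](C(C)=C)CC(=O)[C@](C)(O)[C@@H]1O | intermediate
8 | 9,10-O-isopropylidene (cis-fused acetonide) derivative of 7 | CC[Si](CC)(CC)O[C@H]1[C@H](C(C)=C)CC(=O)[C@]2(C)OC(C)(C)O[C@H]12 | intermediate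
9 | lithium enolate of 8 (C1(OLi)=C6) | CC[Si](CC)(CC)O[C@H]1[C@H](C(C)=C)C=C([O-])[C@]2(C)OC(C)(C)O[C@H]12.[Li+] | intermediate
10 | 6α-allyl ketone (allyl equatorial, trans to C7 isopropenyl) | CC[Si](CC)(CC)O[C@H]1[C@H](C(C)=C)[C@@H](CC=C)C(=O)[C@]2(C)OC(C)(C)O[C@H]12 | intermediate
11 | tertiary alcohol: C1 vinyl α (axial, cis to the C6 allyl), C1–OH β | CC[Si](CC)(CC)O[C@H]1[C@H](C(C)=C)[C@@H](CC=C)[C@@](O)(C=C)[C@]2(C)OC(C)(C)O[C@H]12 | intermediate
12 | as 11, with (E)-prop-1-enyl at C6 | CC[Si](CC)(CC)O[C@H]1[C@H](C(C)=C)[C@@H](/C=C/C)[C@@](O)(C=C)[C@]2(C)OC(C)(C)O[C@H]12 | intermediate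
13 | potassium enolate of 14 (C1(OK)=C2, C3 trans to C10; Z C5=C6) | CC[Si](CC)(CC)O[C@H]1[C@H](C(C)=C)/C=C\[C@H](C)C/C=C(\[O-])[C@]2(C)OC(C)(C)O[C@H]12.[K+] | intermediate
14 | (Z)-cyclodec-5-enone: C1 ketone, 4R methyl, Z C5=C6, C7 isopropenyl, C8–OSiEt3, 9,10-acetonide (C7–C10 as in target) | CC[Si](CC)(CC)O[C@H]1[C@H](C(C)=C)/C=C\[C@H](C)CCC(=O)[C@]2(C)OC(C)(C)O[C@H]12 | intermediate
15 | 14 with C12 hydroxylated (C7 bears 3-hydroxyprop-1-en-2-yl) | CC[Si](CC)(CC)O[C@H]1[C@H](C(CO)=C)/C=C\[C@H](C)CCC(=O)[C@]2(C)OC(C)(C)O[C@H]12 | intermediate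
16 | tetraol ketone: C12–OH, C8–OH, C9–OH, C10–OH free (may sit partly as the C1/C8 hemiketal) | O[C@H]1[C@H](C(CO)=C)/C=C\[C@H](C)CCC(=O)[C@](C)(O)[C@@H]1O | intermediate
17 | C12 enal of 16 | O[C@H]1[C@H](C(C=O)=C)/C=C\[C@H](C)CCC(=O)[C@](C)(O)[C@@H]1O | intermediate
18 | 8,12-lactol (C12 hemiacetal, either epimer) | C=C1C(O)O[C@H]2[C@H]1/C=C\[C@H](C)CCC(=O)[C@](C)(O)[C@@H]2O | intermediate
19 | α-methylene 8,12-lactone with C9–OH and C10–OH free, Z C5=C6 | C=C1C(=O)O[C@H]2[C@H]1/C=C\[C@H](C)CCC(=O)[C@](C)(O)[C@@H]2O | intermediate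
20 | 9-O-isobutyrate of 19 | C=C1C(=O)O[C@H]2[C@H]1/C=C\[C@H](C)CCC(=O)[C@](C)(O)[C@@H]2OC(=O)C(C)C | intermediate
21 | (5S,6R)-cis-5,6-epoxide of 20 (oxirane oxygen on the ring face opposite the C4 methyl and C11) | C=C1C(=O)O[C@H]2[C@H]1[C@H]3O[C@H]3[C@H](C)CCC(=O)[C@](C)(O)[C@@H]2OC(=O)C(C)C | intermediate
22 | CNP0203887.1 (4R,5R,6R,7R,8S,9R,10R) | C=C1C(=O)O[C@H]2[C@H]1[C@@H](O)[C@H](OC(=O)CC(C)C)[C@H](C)CCC(=O)[C@](C)(O)[C@@H]2OC(=O)C(C)C | target

**Totals**
Total steps: 15. Longest linear sequence: 15 (from (R)-carvone).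

**Three steps most likely to fail** (route order; step 15 is the most uncertain)

Step 4 (site-selective oxidation of one of two secondary alcohols, and with it the directed dihydroxylation of step 3). The fallback sets out from 4 and fixes the regiochemistry by bond construction instead of by sterics. Hydroxyl-directed mCPBA epoxidation (CH2Cl2, 0 °C) gives the syn-epoxy alcohol F1. Ti(OiPr)4 with benzoic acid opens it at C1 (the distal carbon of the 2,3-epoxy alcohol, also the trans-diaxial mode) to give the C1 benzoate diol F2. Now only the C9/C10 cis-diol is free, so 2-methoxypropene/PPTS gives the acetonide benzoate F3. DIBAL-H (CH2Cl2, −78 °C) frees the C1 alcohol F4, and IBX oxidation returns to the route at 8.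

Step 9 (anionic oxy-Cope of an axial-vinyl, cis-dialkenyl alkoxide: rate, chair versus boat, hence Z/E and C4). The fallback sets out from 12 and uses the neutral silyloxy-Cope. N-(trimethylsilyl)imidazole gives the trimethylsilyl ether F5. Heating in toluene at 190 °C (sealed tube) rearranges it to the silyl enol ether F6; the all-carbon Cope of the isopropenyl/propenyl pair is reversible and favours the cyclohexane, so it does not drain material. K2CO3/MeOH at 0 °C returns to the route at 14.

Step 15 (intermolecular SN2 on a medium-ring cis-epoxide: backside access at C5 is crowded by the transannular C1 ketone and C10–OH, and C5/C6 regiochemistry is substrate-controlled). The fallback sets out from 21 and uses the transannular ketone instead of fighting it. TBSOTf/2,6-lutidine (CH2Cl2, −78 °C) silylates C10–OH and activates the oxirane, which is opened at C5 from inside the ring by the C1 carbonyl oxygen (six-membered participation, inversion). Aqueous work-up gives the bis-silyl hydroxy ketone F7, with C5–OH free (in equilibrium with its 1,5-hemiketal) and C6–O already silylated. Isovaleric anhydride/DMAP then acylates the only free secondary alcohol to give the C5 isovalerate F8, and HF·pyridine returns to the route at 22.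

**Further compounds**

F1 | step 4 | syn-epoxy alcohol: 10,1-epoxide β (cis to C9–OH), C8–OSiEt3 α | CC[Si](CC)(CC)O[C@H]1[C@H](C(C)=C)C[C@@H]2O[C@]2(C)[C@@H]1O
F2 | step 4 | C1 benzoate diol: C1–OBz α, C10–OH β, C9–OH β | CC[Si](CC)(CC)O[C@H]1[C@H](C(C)=C)C[C@@H](OC(=O)c2ccccc2)[C@](C)(O)[C@@H]1O
F3 | step 4 | 9,10-acetonide of F2 | CC[Si](CC)(CC)O[C@H]1[C@H](C(C)=C)C[C@@H](OC(=O)c3ccccc3)[C@]2(C)OC(C)(C)O[C@H]12
F4 | step 4 | C1 alcohol (C1–OH α) with 9,10-acetonide | CC[Si](CC)(CC)O[C@H]1[C@H](C(C)=C)C[C@@H](O)[C@]2(C)OC(C)(C)O[C@H]12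
F5 | step 9 | C1 trimethylsilyl ether of 12 | CC[Si](CC)(CC)O[C@H]1[C@H](C(C)=C)[C@@H](/C=C/C)[C@@](O[Si](C)(C)C)(C=C)[C@]2(C)OC(C)(C)O[C@H]12
F6 | step 9 | trimethylsilyl enol ether of 14 (C1(OSiMe3)=C2, Z C5=C6) | CC[Si](CC)(CC)O[C@H]1[C@H](C(C)=C)/C=C\[C@H](C)C/C=C(\O[Si](C)(C)C)[C@]2(C)OC(C)(C)O[C@H]12
F7 | step 15 | 6,10-bis-O-TBS hydroxy ketone with free (5R)-OH | C=C1C(=O)O[C@H]2[C@H]1[C@@H](O[Si](C)(C)C(C)(C)C)[C@H](O)[C@H](C)CCC(=O)[C@](C)(O[Si](C)(C)C(C)(C)C)[C@@H]2OC(=O)C(C)C
F8 | step 15 | 6,10-bis-O-TBS ether of the target | C=C1C(=O)O[C@H]2[C@H]1[C@@H](O[Si](C)(C)C(C)(C)C)[C@H](OC(=O)CC(C)C)[C@H](C)CCC(=O)[C@](C)(O[Si](C)(C)C(C)(C)C)[C@@H]2OC(=O)C(C)C
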